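## Analysis of the target

Compound 18 is a 3-hydroxyisoflavanone: a chroman-4-one (benzo ring A fused to the pyranone ring C) with a free hydroxyl at C7, and at C3 both a hydroxyl and the aryl ring B. C3 is the only stereocentre. It is a quaternary, tertiary benzylic α-ketol carbon bonded to OH, the C2 methylene, the C4 carbonyl and C1' of ring B, and the SMILES descriptor corresponds to (R), so the problem is one of absolute control only. Ring B is pentasubstituted: C1' carries C3, C2' and C3' carry free hydroxyls, C4' a methoxy group, C5' a 1,1-dimethylallyl group, and only C6' carries hydrogen. The sensitive groups are the terminal vinyl group (which rules out hydrogenolysis and free electrophilic halogen), the electron-rich catechol, and the α-ketol, which strong acid can dehydrate towards the isoflavone. The difficulty lies in ring B, where three contiguous oxygens must end up differentiated next to a tert-alkyl group, and in the fully substituted carbinol C3. The strategy rests on the fact that the six carbons of ring B map onto a polyketide-like chain. C1'–C2'–C3' correspond to C2–C3–C4 of an acetoacetate that already carries the C3' oxygen. C4'–C5'–C6' correspond to an acrylic acid unit whose α-carbon already carries the dimethylallyl group. The ring then closes by forming C3'–C4' and C1'–C6'.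

## Retrosynthetic reasoning

**18 from 17.** The last operation only releases the three phenols. Acetal protection is chosen because the vinyl group forbids hydrogenolysis, and because these groups survive the organolithium, carbonate and carbene steps that precede. 17 is therefore the tris(methoxymethyl) ether of 18.

**17 from 16.** The C3–C4 bond is cut. C3 is a tertiary α-ketol, so this is the benzoin bond. Cutting here removes the only stereocentre and ring C together and leaves the achiral keto aldehyde 16. A cut at C3–C1' would require a hindered aryl nucleophile to add to a 1,2-dicarbonyl. A cut at O1–C2 as the final bond would require the quaternary carbinol to be set in an open chain. In the forward direction a chiral carbene must turn the aldehyde, not the ketone, into the acyl anion equivalent and deliver it to one face of the aryl ketone.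

**16 from 13 and 15.** The O1–C2 ether bond is cut, giving the phenol 15 and the chloromethyl ketone 13. The forward reaction is a phenoxide displacement at a primary, carbonyl-activated carbon. 15 comes from 14 by protection of the unchelated hydroxyl.

**13 back to 9.** C2 of the chromanone is added to the ester carbon of 12 as a halomethyl carbanion equivalent, so the benzoate ester of ring B is the direct precursor of the C3 carbon. Before that, the benzyl group of 9 has to be exchanged (12 from 11 from 10) because it could not be removed at the end without reducing the vinyl group. The 4-O-methyl group is placed first (10 from 9), while the 2-hydroxyl is held in a hydrogen bond to the ester and the 3-oxygen is benzylated.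

**9 from 7 and 6, through 8.** Ring B is cut at C3'–C4' and C1'–C6'. This gives the keto ester 7, which supplies C1', C2', C3', the ester carbon and the benzylated oxygen, and the acyl chloride 6, which supplies C4', C5', C6' and the dimethylallyl group. The cut is made here because each of the five substituents is then fixed by the connectivity of an open-chain precursor and not by selectivity on an arene. The forward reaction must first join the terminal carbanion of doubly deprotonated 7 to the acyl carbon of 6, giving 8, and then close C2 of the chain onto the methoxymethylene carbon with loss of methanol.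

**6 from 1 and 2.** The acyl chloride 6 comes from the acid 5, the acid from the ester 4, and 4 from the formyl ester 3 by O-methylation. 3 is the crossed Claisen product of the commercial ester 1 and the formate 2. The quaternary carbon with its vinyl group is bought in 1.

## Alternatives that were turned down

**Alternative 1:** C3 is assembled from three components. The C3–O and C2–C3 bonds are cut, leading back to the aryldiazoacetate A1, water and formaldehyde A2. In the forward step Rh2(OAc)4 converts A1 into a carbene, water adds to give an oxonium ylide or its enol, and a chiral phosphoric acid steers the addition to A2, giving the diol ester A3 with the quaternary carbinol in place.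
- For: the tertiary hydroxyl, the C2 carbon and the configuration are installed in a single convergent step from very simple reagents, before any ring closure. On convergence at C3 it is at least as attractive as a benzoin closure.
- Against: the carbene centre of A1 sits beside an ortho silyloxy group, which slows ylide formation and can itself be attacked by the carbene. The 1,2-hydrogen shift to the plain O–H insertion product competes with trapping by A2. A3 must still be joined to ring A twice, by an ether bond at the primary hydroxyl and by a C4–C4a acylation, each in the presence of the free tertiary alcohol.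
- Comparison: it leaves the pentasubstituted ring B unsolved and adds several steps after its key step. The chosen route solves ring B directly and then needs one catalytic step for ring C and C3 together.

**Alternative 2:** The C4–C4a bond is cut, leading back to the benzofuranone A4, in which the 2'-oxygen is tied up as a lactone with the future C4 carbon and ring A is tethered as an aryl bromide. Bromine–lithium exchange with t-BuLi gives an aryllithium that attacks the lactone carbonyl, closes ring C and releases the 2'-phenoxide, giving A5.
- For: the closure is intramolecular and fast at low temperature. C3 has no enolisable hydrogen and cannot be scrambled. The lactone distinguishes the 2'- and 3'-oxygens without extra steps, a point on which this plan is stronger than the chosen one.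
- Against: A4 contains the quaternary α-alkoxy lactone carbon in enantiopure form, so a separate asymmetric step is needed before the key step. t-BuLi can add to the lactone carbonyl in competition with the exchange. The acetal groups can direct unwanted ortho-lithiation. Ring B must still be made.
- Comparison: it is longer and moves the stereochemical problem to an earlier, harder intermediate. The chosen route sets C3 catalytically in the ring-closing step.

**Alternative 3:** The C3–C4 bond is cut and the keto aldehyde A7 is closed to A8 by a chiral triazolylidene carbene. The weight of that plan lies on this closure, and ring B would be taken from an existing arene such as A6, elaborated by phenol alkylations and an aromatic Claisen rearrangement.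
- For: the closure is the most direct access to ring C and C3. On this point the alternative is equally strong, since A7 and A8 are the same structures as 16 and 17 and the same closure serves as the endgame here. An arene-based ring B would also use only long-established reactions and could be somewhat shorter, so it is stronger on reliability of the early steps.
- Against: the three neighbouring hydroxyls of A6 must be told apart by selectivity alone. The tert-alkyl group must be introduced by a high-temperature rearrangement, under which ortho-(1,1-dimethylallyl)phenols tend to cyclise or rearrange further. The acetyl group must be α-halogenated in the presence of the vinyl group.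
- Comparison: the chosen strategy places every substituent of ring B by construction, delivers the oxygens already differentiated, carries the dimethylallyl group in from a cheap ester without a thermal step, and provides an ester as the handle for the halomethyl ketone. The price is a ring-forming step that is untested on this substitution pattern.

Key step: step 5

**Assumptions (remarks on the chemistry):**
- Compounds 4–6 are drawn as the E isomers (methoxy trans to the carbonyl group). Either geometry or a mixture serves, because the methoxymethylene carbon becomes tetrahedral during the closure in step 5.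
- The (5aR,10bS) antipode of the aminoindanol triazolium salt is taken to give the (3R) carbinol. Both antipodes derive from commercial cis-1-amino-2-indanol, so the other salt is substituted without further change should the sense of induction be the opposite.
- Enolates, phenoxides and other simple deprotonated forms of numbered compounds are treated as the same compound. Only intermediates of new constitution receive a number.

## Route

Step 1
Reactants: 1 methyl 3,3-dimethylpent-4-enoate; 2 methyl formate
Product: 3 methyl 2-formyl-3,3-dimethylpent-4-enoate (racemic, in equilibrium with its hydroxymethylene enol)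
Conditions: LiN(i-Pr)2 (1.1 equiv), THF, −78 °C; 2 (3 equiv), −78 → 0 °C; 1 M HCl to pH 3
Reagents that add atoms: none
Why: Crossed Claisen condensation (α-formylation) of the lithium ester enolate with a non-enolisable formate; the released methoxide deprotonates the β-formyl ester and drives the reaction, and self-condensation of the neopentyl-type ester is slow.

Step 2
Reactants: 3 methyl 2-formyl-3,3-dimethylpent-4-enoate
Product: 4 methyl (2E)-3-methoxy-2-(2-methylbut-3-en-2-yl)prop-2-enoate
Conditions: Me2SO4 (1.2 equiv), K2CO3 (1.5 equiv), DMF, 0 °C → rt
Reagents that add atoms: dimethyl sulfate, COS(=O)(=O)OC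
Why: O-alkylation of the formyl ester enolate by a hard electrophile in a dipolar aprotic solvent, the standard β-methoxyacrylate synthesis; C-methylation is disfavoured at the carbon next to the quaternary centre.

Step 3
Reactants: 4 methyl (2E)-3-methoxy-2-(2-methylbut-3-en-2-yl)prop-2-enoate
Product: 5 (2E)-3-methoxy-2-(2-methylbut-3-en-2-yl)prop-2-enoic acid
Conditions: LiOH·H2O (3 equiv), THF/MeOH/H2O, 50 °C; 1 M HCl to pH 3, 0 °C
Reagents that add atoms: lithium hydroxide, [Li+].[OH-]
Why: Ester saponification; the vinylogous carbonate character of the β-methoxyacrylate protects the enol ether from base, and cold, brief acidification avoids its hydrolysis.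

Step 4
Reactants: 5 (2E)-3-methoxy-2-(2-methylbut-3-en-2-yl)prop-2-enoic acid
Product: 6 (2E)-3-methoxy-2-(2-methylbut-3-en-2-yl)prop-2-enoyl chloride
Conditions: (COCl)2 (1.3 equiv), DMF (cat.), CH2Cl2, 0 °C → rt; evaporation, used crude
Reagents that add atoms: oxalyl chloride, O=C(Cl)C(=O)Cl
Why: Acid chloride formation through the chloroiminium catalyst; the acid has no α-hydrogen, so no ketene can form, and the electron-poor enol ether and the monosubstituted alkene should not add HCl under these conditions.

Step 5
Reactants: 7 ethyl 4-(benzyloxy)-3-oxobutanoate; 6 (2E)-3-methoxy-2-(2-methylbut-3-en-2-yl)prop-2-enoyl chloride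
Product: 9 ethyl 3-(benzyloxy)-2,4-dihydroxy-5-(2-methylbut-3-en-2-yl)benzoate, via acyclic diketo ester 8 (not isolated)
Conditions: 7 (2.2 equiv), LiN(i-Pr)2 (4.4 equiv), THF, −78 → 0 °C; 6 (1.0 equiv), −78 → 0 °C; then EtOH, rt → 50 °C; 1 M HCl to pH 4, 0 °C
Reagents that add atoms: none
Why: Double deprotonation of 7 gives the 2,4-dienolate, whose last-formed C4 carbanion is the most nucleophilic site and attacks the acyl chloride carbon of 6 (the C3'–C4' bond); a second equivalent of dienolate takes up the acidic C4–H of 8, which is why 7 is used in excess. In the ethanolic lithium ethoxide formed on adding EtOH, the C2 carbanion, flanked by ester and ketone, adds to the methoxymethylene carbon and methoxide is expelled (the C1'–C6' bond), a 6-endo-trig addition–elimination that closes the carbocycle, and two enolisations then give the arene, which makes the closure irreversible. The closest known reactions are the γ-acylation of acetoacetate dianions and the cycloaromatisation of 3,5-dioxo esters with a masked carbonyl at C7 to 2,4-dihydroxybenzoates, as in formal (3+3) resorcylate syntheses from 1,3-dicarbonyl dianion equivalents and 3-alkoxyenoyl electrophiles. No stereocentre is formed. The regiochemistry requires the dienolate terminus to attack the carbonyl carbon and not the enol ether carbon: the acyl chloride is by far the faster electrophile at −78 °C, the enol ether carbon is deactivated by its own oxygen, and the tert-alkyl group on the neighbouring carbon twists the carbonyl out of conjugation and so lowers the vinylogous reactivity further. If the enol oxygen at C3 closes first to a 4-pyranone, ethoxide should reopen it at its unsubstituted ring CH and the chain recloses through carbon, so that path also ends in 9. The product emerges with the three oxygens differentiated: the 2-hydroxyl chelated to the ester, the 3-oxygen benzylated and the 4-hydroxyl free.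

Step 6
Reactants: 9 ethyl 3-(benzyloxy)-2,4-dihydroxy-5-(2-methylbut-3-en-2-yl)benzoate
Product: 10 ethyl 3-(benzyloxy)-2-hydroxy-4-methoxy-5-(2-methylbut-3-en-2-yl)benzoate
Conditions: MeI (1.2 equiv), K2CO3 (1.05 equiv), acetone, rt
Reagents that add atoms: iodomethane, CI
Why: Williamson methylation of the more acidic 4-phenoxide (para to the ester); the 2-hydroxyl is held in the hydrogen bond to the ester carbonyl and reacts only under forcing conditions. Methylating here also removes the free hydroxyl ortho to the dimethylallyl group before any acidic step.

Step 7
Reactants: 10 ethyl 3-(benzyloxy)-2-hydroxy-4-methoxy-5-(2-methylbut-3-en-2-yl)benzoate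
Product: 11 ethyl 2,3-dihydroxy-4-methoxy-5-(2-methylbut-3-en-2-yl)benzoate
Conditions: BCl3 (3 equiv), C6HMe5 (3 equiv), CH2Cl2, −78 °C; MeOH quench, −78 °C → rt
Reagents that add atoms: none
Why: Lewis-acid debenzylation with a non-Lewis-basic cation scavenger, which leaves the vinyl group untouched where hydrogenolysis would not; pentamethylbenzene captures the benzyl cation, and at −78 °C the methyl ether, which is not ortho to the carbonyl, should persist.

Step 8
Reactants: 11 ethyl 2,3-dihydroxy-4-methoxy-5-(2-methylbut-3-en-2-yl)benzoate
Product: 12 ethyl 4-methoxy-2,3-bis(methoxymethoxy)-5-(2-methylbut-3-en-2-yl)benzoate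
Conditions: NaH (2.5 equiv), MOMCl (2.6 equiv), DMF, 0 °C → rt, under argon
Reagents that add atoms: chloromethyl methyl ether, COCCl
Why: Double O-alkylation of the catecholate; full deprotonation with NaH overcomes the chelation of the 2-hydroxyl, and the ester is stable to these conditions.

Step 9
Reactants: 12 ethyl 4-methoxy-2,3-bis(methoxymethoxy)-5-(2-methylbut-3-en-2-yl)benzoate
Product: 13 2-chloro-1-[4-methoxy-2,3-bis(methoxymethoxy)-5-(2-methylbut-3-en-2-yl)phenyl]ethan-1-one
Conditions: ICH2Cl (1.5 equiv), MeLi·LiBr (1.4 equiv), THF, −78 °C; AcOH, −78 °C → rt
Reagents that add atoms: chloroiodomethane, ClCI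
Why: Carbenoid homologation of an ester to an α-chloroketone: chloromethyllithium, made by iodine–lithium exchange in the presence of the ester, adds once, and the tetrahedral lithium hemiketal alkoxide, further held by the ortho acetal oxygen, survives at −78 °C until protonation. This avoids electrophilic halogen, which the vinyl group would not tolerate.

Step 10
Reactants: 14 2,4-dihydroxybenzaldehyde
Product: 15 2-hydroxy-4-(methoxymethoxy)benzaldehyde
Conditions: MOMCl (1.1 equiv), K2CO3 (1.2 equiv), acetone, 0 °C → rt
Reagents that add atoms: chloromethyl methyl ether, COCCl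
Why: Selective alkylation of the 4-hydroxyl; the 2-hydroxyl is hydrogen-bonded to the aldehyde and much less reactive towards a weak base.

Step 11
Reactants: 13 2-chloro-1-[4-methoxy-2,3-bis(methoxymethoxy)-5-(2-methylbut-3-en-2-yl)phenyl]ethan-1-one; 15 2-hydroxy-4-(methoxymethoxy)benzaldehyde
Product: 16 2-{2-[4-methoxy-2,3-bis(methoxymethoxy)-5-(2-methylbut-3-en-2-yl)phenyl]-2-oxoethoxy}-4-(methoxymethoxy)benzaldehyde
Conditions: K2CO3 (1.5 equiv), NaI (0.1 equiv), acetone, rt
Reagents that add atoms: none
Why: Williamson ether synthesis at a primary α-keto carbon with in situ Finkelstein activation; keeping the mixture at room temperature avoids the aldol closure of the product to a benzofuran (Rap–Stoermer condensation), which needs heat.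

Step 12
Reactants: 16 2-{2-[4-methoxy-2,3-bis(methoxymethoxy)-5-(2-methylbut-3-en-2-yl)phenyl]-2-oxoethoxy}-4-(methoxymethoxy)benzaldehyde
Product: 17 (3R)-3-hydroxy-3-[4-methoxy-2,3-bis(methoxymethoxy)-5-(2-methylbut-3-en-2-yl)phenyl]-7-(methoxymethoxy)-2,3-dihydro-4H-chromen-4-one
Conditions: (5aR,10bS)-5a,10b-dihydro-2-(pentafluorophenyl)-4H,6H-indeno[2,1-b][1,2,4]triazolo[4,3-d][1,4]oxazin-2-ium tetrafluoroborate (10 mol%), Et3N (10 mol%), toluene, rt, under argon
Reagents that add atoms: none
Why: Intramolecular crossed aldehyde–ketone benzoin reaction: the carbene adds to the aldehyde, the Breslow intermediate attacks the tethered aryl ketone in a 6-exo-trig closure, and release of the catalyst gives the tertiary α-ketol. The fused indane of the catalyst shields one face of the acyl anion equivalent, so the ketone is approached from a single face and C3 is set under catalyst control; the weak amine base keeps aldol pathways of the keto aldehyde slow.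

Step 13
Reactants: 17 (3R)-3-hydroxy-3-[4-methoxy-2,3-bis(methoxymethoxy)-5-(2-methylbut-3-en-2-yl)phenyl]-7-(methoxymethoxy)-2,3-dihydro-4H-chromen-4-one
Product: 18 (3R)-3-[2,3-dihydroxy-4-methoxy-5-(2-methylbut-3-en-2-yl)phenyl]-3,7-dihydroxy-2,3-dihydro-4H-chromen-4-one
Conditions: conc. aq. HCl (cat.), MeOH, 40 °C, under argon
Reagents that add atoms: none
Why: Acid-catalysed acetal exchange releases the three phenols as methanol takes up the methoxymethyl groups. C3 has no hydrogen and cannot epimerise, and dilute acid at this temperature should neither ionise the α-ketol nor protonate the monosubstituted alkene, which has no free ortho hydroxyl beside it.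

## Compound list

1 | methyl 3,3-dimethylpent-4-enoate | COC(=O)CC(C)(C)C=C | starting material
2 | methyl formate | COC=O | starting material
3 | methyl 2-formyl-3,3-dimethylpent-4-enoate (racemic, enolisable) | COC(=O)C(C=O)C(C)(C)C=C | intermediate
4 | methyl (2E)-3-methoxy-2-(2-methylbut-3-en-2-yl)prop-2-enoate | CO/C=C(\C(C)(C)C=C)C(=O)OC | intermediate
5 | (2E)-3-methoxy-2-(2-methylbut-3-en-2-yl)prop-2-enoic acid | CO/C=C(\C(C)(C)C=C)C(=O)O | intermediate
6 | (2E)-3-methoxy-2-(2-methylbut-3-en-2-yl)prop-2-enoyl chloride | CO/C=C(\C(C)(C)C=C)C(=O)Cl | intermediate
7 | ethyl 4-(benzyloxy)-3-oxobutanoate | CCOC(=O)CC(=O)COCc1ccccc1 | starting material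
8 | ethyl (6E)-4-(benzyloxy)-7-methoxy-6-(2-methylbut-3-en-2-yl)-3,5-dioxohept-6-enoate (racemic at C4, enolisable; not isolated) | CCOC(=O)CC(=O)C(OCc1ccccc1)C(=O)/C(=C/OC)C(C)(C)C=C | intermediate
9 | ethyl 3-(benzyloxy)-2,4-dihydroxy-5-(2-methylbut-3-en-2-yl)benzoate | CCOC(=O)c1cc(C(C)(C)C=C)c(O)c(OCc2ccccc2)c1O | intermediate
10 | ethyl 3-(benzyloxy)-2-hydroxy-4-methoxy-5-(2-methylbut-3-en-2-yl)benzoate | CCOC(=O)c1cc(C(C)(C)C=C)c(OC)c(OCc2ccccc2)c1O | intermediate
11 | ethyl 2,3-dihydroxy-4-methoxy-5-(2-methylbut-3-en-2-yl)benzoate | CCOC(=O)c1cc(C(C)(C)C=C)c(OC)c(O)c1O | intermediate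
12 | ethyl 4-methoxy-2,3-bis(methoxymethoxy)-5-(2-methylbut-3-en-2-yl)benzoate | CCOC(=O)c1cc(C(C)(C)C=C)c(OC)c(OCOC)c1OCOC | intermediate
13 | 2-chloro-1-[4-methoxy-2,3-bis(methoxymethoxy)-5-(2-methylbut-3-en-2-yl)phenyl]ethan-1-one | C=CC(C)(C)c1cc(C(=O)CCl)c(OCOC)c(OCOC)c1OC | intermediate
14 | 2,4-dihydroxybenzaldehyde | O=Cc1ccc(O)cc1O | starting material
15 | 2-hydroxy-4-(methoxymethoxy)benzaldehyde | COCOc1ccc(C=O)c(O)c1 | intermediate
16 | 2-{2-[4-methoxy-2,3-bis(methoxymethoxy)-5-(2-methylbut-3-en-2-yl)phenyl]-2-oxoethoxy}-4-(methoxymethoxy)benzaldehyde | C=CC(C)(C)c1cc(C(=O)COc2cc(OCOC)ccc2C=O)c(OCOC)c(OCOC)c1OC | intermediate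
17 | (3R)-3-hydroxy-3-[4-methoxy-2,3-bis(methoxymethoxy)-5-(2-methylbut-3-en-2-yl)phenyl]-7-(methoxymethoxy)-2,3-dihydro-4H-chromen-4-one | C=CC(C)(C)c1cc([C@@]2(O)COc3cc(OCOC)ccc3C2=O)c(OCOC)c(OCOC)c1OC | intermediate
18 | (3R)-3-[2,3-dihydroxy-4-methoxy-5-(2-methylbut-3-en-2-yl)phenyl]-3,7-dihydroxy-2,3-dihydro-4H-chromen-4-one | C=CC(C)(C)c1cc([C@@]2(O)COc3cc(O)ccc3C2=O)c(O)c(O)c1OC | target

## Step count and least certain steps

Total: 13 steps. Longest linear sequence: 12 steps (steps 1–9 and 11–13, from 1 to 18); step 10 prepares the ring A fragment.

**Step 5 (key step).** The acylation may stall, because the acylated chain is more acidic than the dienolate and the acyl chloride is hindered by its α-tert-alkyl group. The terminus may instead attack the enol ether carbon, which would invert the oxygen pattern. The chain may also close through oxygen and fail to reopen.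
Fallback, from 7 back to 9: the dimethylallyl group is no longer carried through the annulation. The dienolate of 7 is acylated with the commercial, α-unsubstituted (E)-3-methoxyacryloyl chloride. The resulting ethyl (6E)-4-(benzyloxy)-7-methoxy-3,5-dioxohept-6-enoate F1 is cyclised in the same way to ethyl 3-(benzyloxy)-2,4-dihydroxybenzoate F2. The unchelated 4-hydroxyl is alkylated with prenyl bromide (K2CO3, acetone) to give ethyl 3-(benzyloxy)-2-hydroxy-4-[(3-methylbut-2-en-1-yl)oxy]benzoate F3. Aromatic Claisen rearrangement (N,N-diethylaniline, 180 °C) then transfers the allyl unit with inversion to C5, the only free ortho position, and gives 9.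

**Step 12.** Facial selectivity may be low, or the closure slow, because the ketone is electron-rich and carries an ortho acetal. The base may instead trigger aldol closure of the keto aldehyde.
Fallback, from 16 back to 17: the ring is closed without asymmetric induction, using the achiral salt 2-(pentafluorophenyl)-6,7-dihydro-5H-pyrrolo[2,1-c][1,2,4]triazol-2-ium tetrafluoroborate and Et3N. This gives racemic 3-hydroxy-3-[4-methoxy-2,3-bis(methoxymethoxy)-5-(2-methylbut-3-en-2-yl)phenyl]-7-(methoxymethoxy)-2,3-dihydro-4H-chromen-4-one F9. The enantiomers are separated by preparative chromatography on a cellulose tris(3,5-dimethylphenylcarbamate) phase, and the (3R) enantiomer is 17.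

**Step 9.** The tetrahedral adduct may collapse before the quench, which allows a second addition of the carbenoid. The carbenoid may also decompose before it reaches the ortho-substituted ester.
Fallback, from 12 back to 13:
- Saponification (LiOH, THF/H2O) gives 4-methoxy-2,3-bis(methoxymethoxy)-5-(2-methylbut-3-en-2-yl)benzoic acid F6.
- Isobutyl chloroformate and N-methylmorpholine convert it into the mixed anhydride 4-methoxy-2,3-bis(methoxymethoxy)-5-(2-methylbut-3-en-2-yl)benzoic 2-methylpropyl carbonic anhydride F7.
- Diazomethane gives 2-diazo-1-[4-methoxy-2,3-bis(methoxymethoxy)-5-(2-methylbut-3-en-2-yl)phenyl]ethan-1-one F8 (the first stage of an Arndt–Eistert sequence).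
- One equivalent of HCl in Et2O at −20 °C converts the diazoketone into 13 (Nierenstein reaction).

**Step 6.** Selectivity may be lost because the 4-hydroxyl lies between a benzyloxy and a tert-alkyl group, so methylation there may slow enough for the chelated 2-hydroxyl to compete.
Fallback, from 9 back to 11: both hydroxyls are methylated (MeI in excess, K2CO3, DMF) to ethyl 3-(benzyloxy)-2,4-dimethoxy-5-(2-methylbut-3-en-2-yl)benzoate F4. BCl3 with pentamethylbenzene then removes the benzyl group at −78 °C, giving ethyl 3-hydroxy-2,4-dimethoxy-5-(2-methylbut-3-en-2-yl)benzoate F5. On warming to 0 °C the same reagent cleaves the methyl ether ortho to the ester carbonyl by chelation, which gives 11 and bypasses 10.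

## Further compounds

F1 | step 5 | ethyl (6E)-4-(benzyloxy)-7-methoxy-3,5-dioxohept-6-enoate | CCOC(=O)CC(=O)C(OCc1ccccc1)C(=O)/C=C/OC
F2 | step 5 | ethyl 3-(benzyloxy)-2,4-dihydroxybenzoate | CCOC(=O)c1ccc(O)c(OCc2ccccc2)c1O
F3 | step 5 | ethyl 3-(benzyloxy)-2-hydroxy-4-[(3-methylbut-2-en-1-yl)oxy]benzoate | CCOC(=O)c1ccc(OCC=C(C)C)c(OCc2ccccc2)c1O
F4 | step 6 | ethyl 3-(benzyloxy)-2,4-dimethoxy-5-(2-methylbut-3-en-2-yl)benzoate | CCOC(=O)c1cc(C(C)(C)C=C)c(OC)c(OCc2ccccc2)c1OC
F5 | step 6 | ethyl 3-hydroxy-2,4-dimethoxy-5-(2-methylbut-3-en-2-yl)benzoate | CCOC(=O)c1cc(C(C)(C)C=C)c(OC)c(O)c1OC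
F6 | step 9 | 4-methoxy-2,3-bis(methoxymethoxy)-5-(2-methylbut-3-en-2-yl)benzoic acid | C=CC(C)(C)c1cc(C(=O)O)c(OCOC)c(OCOC)c1OC
F7 | step 9 | 4-methoxy-2,3-bis(methoxymethoxy)-5-(2-methylbut-3-en-2-yl)benzoic 2-methylpropyl carbonic anhydride | C=CC(C)(C)c1cc(C(=O)OC(=O)OCC(C)C)c(OCOC)c(OCOC)c1OC
F8 | step 9 | 2-diazo-1-[4-methoxy-2,3-bis(methoxymethoxy)-5-(2-methylbut-3-en-2-yl)phenyl]ethan-1-one | C=CC(C)(C)c1cc(C(=O)C=[N+]=[N-])c(OCOC)c(OCOC)c1OC
F9 | step 12 | racemic 3-hydroxy-3-[4-methoxy-2,3-bis(methoxymethoxy)-5-(2-methylbut-3-en-2-yl)phenyl]-7-(methoxymethoxy)-2,3-dihydro-4H-chromen-4-one | C=CC(C)(C)c1cc(C2(O)COc3cc(OCOC)ccc3C2=O)c(OCOC)c(OCOC)c1OC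
A1 | alternative 1 | ethyl 2-[2,3-bis(tert-butyldimethylsilyloxy)-4-methoxy-5-(2-methylbut-3-en-2-yl)phenyl]-2-diazoacetate | C=CC(C)(C)c1cc(C(=[N+]=[N-])C(=O)OCC)c(O[Si](C)(C)C(C)(C)C)c(O[Si](C)(C)C(C)(C)C)c1OC
A2 | alternative 1 | formaldehyde | C=O
A3 | alternative 1 | ethyl (2R)-2-[2,3-bis(tert-butyldimethylsilyloxy)-4-methoxy-5-(2-methylbut-3-en-2-yl)phenyl]-2,3-dihydroxypropanoate | C=CC(C)(C)c1cc([C@@](O)(CO)C(=O)OCC)c(O[Si](C)(C)C(C)(C)C)c(O[Si](C)(C)C(C)(C)C)c1OC
A4 | alternative 2 | (3R)-3-{[2-bromo-5-(methoxymethoxy)phenoxy]methyl}-6-methoxy-3,7-bis(methoxymethoxy)-5-(2-methylbut-3-en-2-yl)-1-benzofuran-2(3H)-one | C=CC(C)(C)c1cc2c(c(OCOC)c1OC)OC(=O)[C@]2(OCOC)COc1cc(OCOC)ccc1Br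
A5 | alternative 2 | (3R)-3-[2-hydroxy-4-methoxy-3-(methoxymethoxy)-5-(2-methylbut-3-en-2-yl)phenyl]-3,7-bis(methoxymethoxy)-2,3-dihydro-4H-chromen-4-one | C=CC(C)(C)c1cc([C@@]2(OCOC)COc3cc(OCOC)ccc3C2=O)c(O)c(OCOC)c1OC
A6 | alternative 3 | 1-(2,3,4-trihydroxyphenyl)ethan-1-one | CC(=O)c1ccc(O)c(O)c1O
A7 | alternative 3 | 2-{2-[4-methoxy-2,3-bis(methoxymethoxy)-5-(2-methylbut-3-en-2-yl)phenyl]-2-oxoethoxy}-4-(methoxymethoxy)benzaldehyde | C=CC(C)(C)c1cc(C(=O)COc2cc(OCOC)ccc2C=O)c(OCOC)c(OCOC)c1OC
A8 | alternative 3 | (3R)-3-hydroxy-3-[4-methoxy-2,3-bis(methoxymethoxy)-5-(2-methylbut-3-en-2-yl)phenyl]-7-(methoxymethoxy)-2,3-dihydro-4H-chromen-4-one | C=CC(C)(C)c1cc([C@@]2(O)COc3cc(OCOC)ccc3C2=O)c(OCOC)c(OCOC)c1OC
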